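**Retrosynthetic overview**

- The strategy rests on ring B (C5–C10, drimane numbering): a cyclohexene whose C7=C8 bond sits between C6 and C9, with a trans C5‑H/C10‑CH3 pair that maps onto the E geometry of a 2‑methyl enal.
- Key disconnection, ring B first: C5–C6 and C9–C10 by a catalytic enantioselective Diels–Alder reaction of 2‑silyloxy diene 6 (C6–C9 with the complete side chain) and enal 9 (C1, C10, C5, C4).
- Ring A second: C1=C2 by methylenation of the formyl group and ring‑closing metathesis with the allyl arm on C4, then saturation with a substitution‑selective Rh catalyst at the enone stage.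
- C9 and the C7=C8 olefin last: enol ether → α‑bromo ketone → C8=C9 enone → dissolving‑metal reduction with enolate triflation → triflate hydrogenolysis.
- Diene 6 comes from farnesyl bromide in three steps, enal 9 from 2,2‑dimethylpent‑4‑enal in one.

Key step: step 5

Assumption and conventions: drimane numbers C1–C10 are used in the text (gem‑dimethyl on C4, angular methyl on C10 defining the β face, methyl on C8, side chain on C9), bicyclic names keep the naphthalene locants of the target, N‑tert‑butylethanimine is taken as a catalogue reagent, and the (S)‑catalyst is assigned from the usual binding model for 2‑substituted enals (the (R)‑catalyst would be used if the sense proved opposite).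

**Route**

Step 1
Reactants: 1 (2E,6E)-farnesyl bromide
Product: 3 (4E,8E)-5,9,13-trimethyltetradeca-4,8,12-trienal, via tert-butyl aldimine 2 (not isolated)
Conditions: N‑tert‑butylethanimine, LDA, THF, −78 → 0 °C; add 1, −78 °C → rt; then aq. oxalic acid, Et2O, rt
Reagents that add atoms: N‑tert‑butylethanimine (CC=NC(C)(C)C); water (O)
Why: Alkylation of the lithium 1‑azaallyl anion of an acetaldehyde imine (Stork metalloenamine alkylation) is an SN2 reaction at the primary allylic bromide that should leave the E,E olefins untouched, and mild acid hydrolysis of imine 2 releases the γ,δ‑unsaturated aldehyde without double‑bond migration.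

Step 2
Reactants: 3 (4E,8E)-5,9,13-trimethyltetradeca-4,8,12-trienal; 4 3-(triphenylphosphoranylidene)butan-2-one
Product: 5 (3E,7E,11E)-3,8,12,16-tetramethylheptadeca-3,7,11,15-tetraen-2-one
Conditions: toluene, 110 °C
Reagents that add atoms: none
Why: Wittig olefination with a stabilised α‑methyl keto ylide should give the (E)‑trisubstituted enone because oxaphosphetane formation is reversible and the acetyl group ends up trans to the chain.

Step 3
Reactants: 5 (3E,7E,11E)-3,8,12,16-tetramethylheptadeca-3,7,11,15-tetraen-2-one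
Product: 6 (3E,7E,11E)-3,8,12,16-tetramethyl-2-[(triisopropylsilyl)oxy]heptadeca-1,3,7,11,15-pentaene
Conditions: TIPSOTf, Et3N, CH2Cl2, 0 °C → rt; chromatography on Et3N‑deactivated silica
Reagents that add atoms: triisopropylsilyl trifluoromethanesulfonate (CC(C)[Si](OS(=O)(=O)C(F)(F)F)(C(C)C)C(C)C)
Why: Soft enolisation of the methyl ketone (silyl triflate and amine) removes an α′‑methyl proton in preference to a γ‑proton and should give the cross‑conjugated 2‑silyloxy diene with the 3E geometry unchanged, TIPS replacing a smaller silyl group for stability towards the acidic catalyst of step 5.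

Step 4
Reactants: 7 2,2-dimethylpent-4-enal; 8 2-(triphenylphosphoranylidene)propanal
Product: 9 (E)-2,4,4-trimethylhepta-2,6-dienal
Conditions: toluene, 110 °C, sealed vessel, prolonged heating
Reagents that add atoms: none
Why: Wittig reaction of the non‑enolisable neopentyl aldehyde with the stabilised formyl ylide should give the (E)‑2‑methyl enal (formyl trans to the tert‑alkyl group) under thermodynamic control, and the hindered conjugated product should not be homologated further.

Step 5
Reactants: 6 (3E,7E,11E)-3,8,12,16-tetramethyl-2-[(triisopropylsilyl)oxy]heptadeca-1,3,7,11,15-pentaene; 9 (E)-2,4,4-trimethylhepta-2,6-dienal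
Product: 10 (1S,2R,6S)-1,3-dimethyl-6-(2-methylpent-4-en-2-yl)-4-[(triisopropylsilyl)oxy]-2-[(3E,7E)-4,8,12-trimethyltrideca-3,7,11-trien-1-yl]cyclohex-3-ene-1-carbaldehyde
Conditions: (S)‑B‑o‑tolyl oxazaborolidine from (S)‑α,α‑diphenylprolinol (22 mol%), Tf2NH (20 mol%), CH2Cl2 (ca. 1 M), −78 → −20 °C, 9 in excess; Et3N quench
Reagents that add atoms: none
Why: The protonated oxazaborolidine binds the formyl oxygen of 9, and the s‑trans enal then adds suprafacially to the s‑cis diene 6 in a concerted but asynchronous [4+2] process in which the C5–C6 bond runs ahead of the C9–C10 bond. The closest known reaction type is the oxazaborolidinium‑catalysed Diels–Alder reaction of (E)‑2‑methyl‑2‑alkenals with 2‑silyloxy‑1,3‑dienes, of which 9 is a more hindered member. Ring B is closed as a six‑membered carbocycle by intermolecular cycloaddition, and the C7=C8 bond appears as a regiodefined silyl enol ether. C10 is set by the catalyst, whose aryl group covers one face of the bound enal so that the diene should add to the Cα Re face, C5 follows from C10 through the E geometry of 9 (formyl and C4 trans, the later trans ring fusion), and C9 comes from the endo position of the formyl group relative to the E‑configured diene terminus (expected 9α side chain). The step needs face selectivity from the catalyst and C6‑to‑C5 regiochemistry, which the 7‑silyloxy group and the C9 alkyl group secure together because both make the unhindered CH2 terminus C6 the nucleophilic end that meets the neopentyl‑like β‑carbon C5. The C9 outcome is not relied on, since steps 9 and 11 rebuild this centre and endo and exo adducts can be taken on together; the low reactivity of the β‑tert‑alkyl enal is the main concern and is met by the strongly acidic triflimide‑activated catalyst (kept in slight excess over the acid), high concentration and the acid‑stable TIPS ether.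

Step 6
Reactants: 10 (1S,2R,6S)-1,3-dimethyl-6-(2-methylpent-4-en-2-yl)-4-[(triisopropylsilyl)oxy]-2-[(3E,7E)-4,8,12-trimethyltrideca-3,7,11-trien-1-yl]cyclohex-3-ene-1-carbaldehyde
Product: 11 (1S,2S,6S)-1-ethenyl-1,3-dimethyl-6-(2-methylpent-4-en-2-yl)-4-[(triisopropylsilyl)oxy]-2-[(3E,7E)-4,8,12-trimethyltrideca-3,7,11-trien-1-yl]cyclohex-3-ene
Conditions: Ph3PCH3Br, KOtBu, THF, 0 °C → rt
Reagents that add atoms: methyltriphenylphosphonium bromide (C[P+](c1ccccc1)(c1ccccc1)c1ccccc1.[Br-])
Why: Wittig methylenation with the small non‑stabilised ylide should convert the hindered but non‑enolisable α‑quaternary aldehyde into the vinyl group without any epimerisation, the TIPS enol ether being stable to the basic medium.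

Step 7
Reactants: 11 (1S,2S,6S)-1-ethenyl-1,3-dimethyl-6-(2-methylpent-4-en-2-yl)-4-[(triisopropylsilyl)oxy]-2-[(3E,7E)-4,8,12-trimethyltrideca-3,7,11-trien-1-yl]cyclohex-3-ene
Product: 12 (1S,4aS,8aS)-2,5,5,8a-tetramethyl-3-[(triisopropylsilyl)oxy]-1-[(3E,7E)-4,8,12-trimethyltrideca-3,7,11-trien-1-yl]-1,4,4a,5,6,8a-hexahydronaphthalene
Conditions: Grubbs second‑generation catalyst (5 mol%), CH2Cl2 (5 mM), 40 °C
Reagents that add atoms: none
Why: Ring‑closing metathesis should initiate at the unhindered allyl terminus and close six‑membered ring A onto the neopentyl vinyl group, the trans‑diequatorial arms on C5 and C10 giving the trans‑fused bicycle, while the trisubstituted chain olefins and the tetrasubstituted enol ether are far slower metathesis partners.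

Step 8
Reactants: 12 (1S,4aS,8aS)-2,5,5,8a-tetramethyl-3-[(triisopropylsilyl)oxy]-1-[(3E,7E)-4,8,12-trimethyltrideca-3,7,11-trien-1-yl]-1,4,4a,5,6,8a-hexahydronaphthalene
Product: 13 (1S,4aS,8aS)-2-bromo-2,5,5,8a-tetramethyl-1-[(3E,7E)-4,8,12-trimethyltrideca-3,7,11-trien-1-yl]-1,4,4a,5,6,8a-hexahydronaphthalen-3(2H)-one
Conditions: NBS (1.05 equiv), NaHCO3, anhydrous THF, −78 → −40 °C; aq. Na2S2O3/NaHCO3 work‑up; used crude
Reagents that add atoms: N‑bromosuccinimide (O=C1CCC(=O)N1Br)
Why: Electrophilic α‑bromination of a silyl enol ether with NBS should occur regiospecifically at C8 because the tetrasubstituted enol ether is far more nucleophilic than the trisubstituted chain olefins or the ring‑A olefin at low temperature without water, and the configuration of the new C8 centre is of no consequence since it is removed in step 9.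

Step 9
Reactants: 13 (1S,4aS,8aS)-2-bromo-2,5,5,8a-tetramethyl-1-[(3E,7E)-4,8,12-trimethyltrideca-3,7,11-trien-1-yl]-1,4,4a,5,6,8a-hexahydronaphthalen-3(2H)-one
Product: 14 (4aS,8aS)-2,5,5,8a-tetramethyl-1-[(3E,7E)-4,8,12-trimethyltrideca-3,7,11-trien-1-yl]-4a,5,6,8a-tetrahydronaphthalen-3(4H)-one
Conditions: Li2CO3, LiBr, DMF, 110 °C
Reagents that add atoms: none
Why: Dehydrobromination of the tertiary α‑bromo ketone with LiBr/Li2CO3 in hot DMF should give the conjugated tetrasubstituted C8=C9 enone as the thermodynamically preferred product (the classical conversion of a 2‑halo‑2‑methylcyclohexanone into 2‑methylcyclohex‑2‑enone), which erases the C9 configuration left by the cycloaddition.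

Step 10
Reactants: 14 (4aS,8aS)-2,5,5,8a-tetramethyl-1-[(3E,7E)-4,8,12-trimethyltrideca-3,7,11-trien-1-yl]-4a,5,6,8a-tetrahydronaphthalen-3(4H)-one
Product: 15 (4aS,8aS)-2,5,5,8a-tetramethyl-1-[(3E,7E)-4,8,12-trimethyltrideca-3,7,11-trien-1-yl]-4a,5,6,7,8,8a-hexahydronaphthalen-3(4H)-one
Conditions: H2 (1 atm), RhCl(PPh3)3 (10 mol%), benzene–EtOH, rt, stopped after one equivalent of H2
Reagents that add atoms: none
Why: Homogeneous hydrogenation with RhCl(PPh3)3 discriminates strongly by olefin substitution, so the cis‑disubstituted C1=C2 bond (an environment like that of Δ1‑steroids, whose α face is open once C9 is sp2) should be saturated while the trisubstituted chain olefins and the tetrasubstituted enone are left alone, which is why this reagent and this stage are preferred over a diimide reduction of the earlier enol ether.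

Step 11
Reactants: 15 (4aS,8aS)-2,5,5,8a-tetramethyl-1-[(3E,7E)-4,8,12-trimethyltrideca-3,7,11-trien-1-yl]-4a,5,6,7,8,8a-hexahydronaphthalen-3(4H)-one
Product: 17 (1R,4aS,8aS)-2,5,5,8a-tetramethyl-1-[(3E,7E)-4,8,12-trimethyltrideca-3,7,11-trien-1-yl]-1,4,4a,5,6,7,8,8a-octahydronaphthalen-3-yl trifluoromethanesulfonate, via lithium enolate 16 (not isolated)
Conditions: Li (2.2 equiv), NH3(l)/THF, t‑BuOH (1.0 equiv), −78 °C; isoprene; evaporate NH3; PhNTf2, THF, 0 °C → rt
Reagents that add atoms: N‑phenylbis(trifluoromethanesulfonimide) (O=S(=O)(N(c1ccccc1)S(=O)(=O)C(F)(F)F)C(F)(F)F)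
Why: Dissolving‑metal (Birch‑type) reduction of the enone gives the C7 enolate regiospecifically while the β‑carbon C9 is protonated axially from the α face, anti to the angular methyl, which places H‑9 α and the side chain equatorial (β) as in the target, and O‑triflation of enolate 16 after removal of ammonia fixes the C7=C8 double bond.

Step 12
Reactants: 17 (1R,4aS,8aS)-2,5,5,8a-tetramethyl-1-[(3E,7E)-4,8,12-trimethyltrideca-3,7,11-trien-1-yl]-1,4,4a,5,6,7,8,8a-octahydronaphthalen-3-yl trifluoromethanesulfonate
Product: 18 (1S,4aS,8aS)-2,5,5,8a-tetramethyl-1-[(3E,7E)-4,8,12-trimethyltrideca-3,7,11-trien-1-yl]-1,4,4a,5,6,7,8,8a-octahydronaphthalene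
Conditions: Pd(OAc)2 (5 mol%), PPh3 (10 mol%), HCO2H, Bu3N, DMF, 60 °C
Reagents that add atoms: none
Why: Palladium‑catalysed formate reduction of an enol triflate (oxidative addition, formate exchange, decarboxylation, reductive elimination) should replace OTf by H without moving the C7=C8 bond, touching the isolated olefins or disturbing C9.

**Compound list**

1 | (2E,6E)-farnesyl bromide [(2E,6E)-1-bromo-3,7,11-trimethyldodeca-2,6,10-triene] | CC(C)=CCC/C(C)=C/CC/C(C)=C/CBr | starting material
2 | (4E,8E)-N-tert-butyl-5,9,13-trimethyltetradeca-4,8,12-trien-1-imine | CC(C)=CCC/C(C)=C/CC/C(C)=C/CCC=NC(C)(C)C | intermediate (not isolated)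
3 | (4E,8E)-5,9,13-trimethyltetradeca-4,8,12-trienal | CC(C)=CCC/C(C)=C/CC/C(C)=C/CCC=O | intermediate
4 | 3-(triphenylphosphoranylidene)butan-2-one | CC(=O)C(C)=P(c1ccccc1)(c1ccccc1)c1ccccc1 | starting material
5 | (3E,7E,11E)-3,8,12,16-tetramethylheptadeca-3,7,11,15-tetraen-2-one | CC(C)=CCC/C(C)=C/CC/C(C)=C/CC/C=C(\C)C(C)=O | intermediate
6 | (3E,7E,11E)-3,8,12,16-tetramethyl-2-[(triisopropylsilyl)oxy]heptadeca-1,3,7,11,15-pentaene (diene of the key step) | CC(C)=CCC/C(C)=C/CC/C(C)=C/CC/C=C(\C)C(=C)O[Si](C(C)C)(C(C)C)C(C)C | intermediate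
7 | 2,2-dimethylpent-4-enal | O=CC(C)(C)CC=C | starting material
8 | 2-(triphenylphosphoranylidene)propanal | O=CC(C)=P(c1ccccc1)(c1ccccc1)c1ccccc1 | starting material
9 | (E)-2,4,4-trimethylhepta-2,6-dienal (dienophile of the key step) | O=C/C(C)=C/C(C)(C)CC=C | intermediate
10 | (1S,2R,6S)-1,3-dimethyl-6-(2-methylpent-4-en-2-yl)-4-[(triisopropylsilyl)oxy]-2-[(3E,7E)-4,8,12-trimethyltrideca-3,7,11-trien-1-yl]cyclohex-3-ene-1-carbaldehyde (endo adduct; side chain cis to CHO; C5 and C10 as in the target, C9 epimeric) | CC(C)=CCC/C(C)=C/CC/C(C)=C/CC[C@@H]1C(C)=C(O[Si](C(C)C)(C(C)C)C(C)C)C[C@@H](C(C)(C)CC=C)[C@]1(C)C=O | intermediate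
11 | (1S,2S,6S)-1-ethenyl-1,3-dimethyl-6-(2-methylpent-4-en-2-yl)-4-[(triisopropylsilyl)oxy]-2-[(3E,7E)-4,8,12-trimethyltrideca-3,7,11-trien-1-yl]cyclohex-3-ene (locants of 10 kept; same spatial arrangement) | CC(C)=CCC/C(C)=C/CC/C(C)=C/CC[C@@H]1C(C)=C(O[Si](C(C)C)(C(C)C)C(C)C)C[C@@H](C(C)(C)CC=C)[C@]1(C)C=C | intermediate
12 | (1S,4aS,8aS)-2,5,5,8a-tetramethyl-3-[(triisopropylsilyl)oxy]-1-[(3E,7E)-4,8,12-trimethyltrideca-3,7,11-trien-1-yl]-1,4,4a,5,6,8a-hexahydronaphthalene (trans-fused; side chain α, trans to the 8a-methyl) | CC(C)=CCC/C(C)=C/CC/C(C)=C/CC[C@@H]1C(C)=C(O[Si](C(C)C)(C(C)C)C(C)C)C[C@H]2C(C)(C)CC=C[C@]12C | intermediate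
13 | (1S,4aS,8aS)-2-bromo-2,5,5,8a-tetramethyl-1-[(3E,7E)-4,8,12-trimethyltrideca-3,7,11-trien-1-yl]-1,4,4a,5,6,8a-hexahydronaphthalen-3(2H)-one (either C2 epimer) | CC(C)=CCC/C(C)=C/CC/C(C)=C/CC[C@@H]1C(C)(Br)C(=O)C[C@H]2C(C)(C)CC=C[C@]12C | intermediate
14 | (4aS,8aS)-2,5,5,8a-tetramethyl-1-[(3E,7E)-4,8,12-trimethyltrideca-3,7,11-trien-1-yl]-4a,5,6,8a-tetrahydronaphthalen-3(4H)-one | CC(C)=CCC/C(C)=C/CC/C(C)=C/CCC1=C(C)C(=O)C[C@H]2C(C)(C)CC=C[C@]12C | intermediate
15 | (4aS,8aS)-2,5,5,8a-tetramethyl-1-[(3E,7E)-4,8,12-trimethyltrideca-3,7,11-trien-1-yl]-4a,5,6,7,8,8a-hexahydronaphthalen-3(4H)-one | CC(C)=CCC/C(C)=C/CC/C(C)=C/CCC1=C(C)C(=O)C[C@H]2C(C)(C)CCC[C@]12C | intermediate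
16 | lithium (1R,4aS,8aS)-2,5,5,8a-tetramethyl-1-[(3E,7E)-4,8,12-trimethyltrideca-3,7,11-trien-1-yl]-1,4,4a,5,6,7,8,8a-octahydronaphthalen-3-olate (H-1 α, side chain β) | [Li+].CC(C)=CCC/C(C)=C/CC/C(C)=C/CC[C@H]1C(C)=C([O-])C[C@H]2C(C)(C)CCC[C@]12C | intermediate (not isolated)
17 | (1R,4aS,8aS)-2,5,5,8a-tetramethyl-1-[(3E,7E)-4,8,12-trimethyltrideca-3,7,11-trien-1-yl]-1,4,4a,5,6,7,8,8a-octahydronaphthalen-3-yl trifluoromethanesulfonate | CC(C)=CCC/C(C)=C/CC/C(C)=C/CC[C@H]1C(C)=C(OS(=O)(=O)C(F)(F)F)C[C@H]2C(C)(C)CCC[C@]12C | intermediate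
18 | (1S,4aS,8aS)-2,5,5,8a-tetramethyl-1-[(3E,7E)-4,8,12-trimethyltrideca-3,7,11-trien-1-yl]-1,4,4a,5,6,7,8,8a-octahydronaphthalene (CNP0141177.1) | CC(C)=CCC/C(C)=C/CC/C(C)=C/CC[C@H]1C(C)=CC[C@H]2C(C)(C)CCC[C@]12C | target

**Summary**

Total steps: 12. Longest linear sequence: 11 (steps 1–3 and 5–12, from farnesyl bromide).

Steps most likely to fail:

1. Step 5. The β‑tert‑alkyl enal may react too slowly, so that the diene is lost to protodesilylation or an open‑chain Michael pathway, or the catalyst may discriminate the enal faces poorly. The fallback sets out from 6 and 9 and comes back at 10. The cycloaddition is run with a stoichiometric achiral Lewis acid (Me2AlCl, CH2Cl2, −78 → −20 °C), which should give 10 as the racemate with the same regio‑ and relative configuration. The formyl group is reduced (NaBH4, EtOH, 0 °C) to the primary alcohol F1, and this is esterified with (S)‑O‑methylmandelic acid (DCC, DMAP, CH2Cl2) to give the (S)‑O‑methylmandelate ester F2 as two diastereomers. The diastereomer with the ring configuration of 10 is separated by chromatography, cleaved with DIBAL‑H (−78 °C) to enantiopure alcohol F1 and oxidised with Dess–Martin periodinane (NaHCO3) to 10.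

2. Step 10. Chemoselectivity may be lost through partial saturation of the chain olefins, or the crowded ring olefin may not turn over on rhodium. The fallback sets out from 14 and comes back at 15. The catalytic hydrogenation is replaced by a metal‑free concerted hydrogen transfer from diimide, generated in portions from 2‑nitrobenzenesulfonyl hydrazide and Et3N (CH2Cl2, rt) and followed to partial conversion with recycling of 14; diimide is small and favours the less substituted olefin. No new compound arises on this path (none F0).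

3. Step 11. The enolate may be protonated by ammonia or tert‑butanol before triflation, or the triflating agent may be consumed by lithium amide, so that ketone rather than triflate is obtained. The fallback sets out from 15 and comes back at 17 through 16. The reduction is quenched with NH4Cl to give the saturated ketone F3 (H‑9 α; C8 epimers). This is converted under equilibrating conditions (TMSCl, NaI, Et3N, MeCN, rt) into the more substituted trimethylsilyl enol ether F4, which is cleaved with MeLi (THF, 0 °C) to regenerate lithium enolate 16 free of amide base and proton sources, and 16 is triflated with PhNTf2 to 17.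

Further compounds
F1 | step 5 | primary alcohol from reduction of the formyl group of 10, {1,3-dimethyl-6-(2-methylpent-4-en-2-yl)-4-[(triisopropylsilyl)oxy]-2-[(3E,7E)-4,8,12-trimethyltrideca-3,7,11-trien-1-yl]cyclohex-3-en-1-yl}methanol with the ring configuration of 10 | CC(C)=CCC/C(C)=C/CC/C(C)=C/CC[C@@H]1C(C)=C(O[Si](C(C)C)(C(C)C)C(C)C)C[C@@H](C(C)(C)CC=C)[C@]1(C)CO
F2 | step 5 | (S)-2-methoxy-2-phenylacetate (O-methylmandelate) ester of F1 | CC(C)=CCC/C(C)=C/CC/C(C)=C/CC[C@@H]1C(C)=C(O[Si](C(C)C)(C(C)C)C(C)C)C[C@@H](C(C)(C)CC=C)[C@]1(C)COC(=O)[C@@H](OC)c2ccccc2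
F0 | step 10 | none | none
F3 | step 11 | (1S,4aS,8aR)-2,5,5,8a-tetramethyl-1-[(3E,7E)-4,8,12-trimethyltrideca-3,7,11-trien-1-yl]octahydronaphthalen-3(2H)-one (saturated ketone, H-1 α, C2 epimers) | CC(C)=CCC/C(C)=C/CC/C(C)=C/CC[C@H]1C(C)C(=O)C[C@H]2C(C)(C)CCC[C@]12C
F4 | step 11 | trimethylsilyl enol ether corresponding to enolate 16, (1R,4aS,8aS)-2,5,5,8a-tetramethyl-3-[(trimethylsilyl)oxy]-1-[(3E,7E)-4,8,12-trimethyltrideca-3,7,11-trien-1-yl]-1,4,4a,5,6,7,8,8a-octahydronaphthalene | CC(C)=CCC/C(C)=C/CC/C(C)=C/CC[C@H]1C(C)=C(O[Si](C)(C)C)C[C@H]2C(C)(C)CCC[C@]12C
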